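## Structural features

The target is a bicyclic diterpenoid acid of the labdane type (ent series, 2R,5R,9R,10R): a trans-fused decalin (rings A and B) with a six-carbon side chain on C9. Ring A carries the gem-dimethyl carbon C4, an equatorial secondary hydroxyl at C2 and the quaternary C10 with its axial methyl C20; ring B carries the exocyclic methylene C8=C17 and the C9 branch. C5, C10 and C9 are contiguous stereocentres (C20 trans to H5, C20 cis to C11); C2 is separated from them by CH2 groups but is 1,3-related to both C4 and C10, so an axial substituent there would meet two axial methyls. The side chain ends in a (13Z)-enoic acid whose acetoxymethyl group C16 is cis to the carboxyl C15. This is an opened butenolide: any free C16 hydroxyl next to an activated C15 carboxyl would lactonise. The allylic acetate is base-labile and the C8 methylene is acid-labile. The real difficulty is the C5–C10 bond, which joins a quaternary carbon to a carbon flanked by the gem-dimethyl centre, together with the relay of absolute configuration from one controllable centre (C9) to C10 and C5. The key step exploits two features. The C2 oxygen is β to quaternary C10 (C2–C1–C10), the pattern left when a cyclopropanol spanning C2, C1 and C10 opens to a β-keto tertiary radical. The C8 methylene next to C7 is the footprint of radical addition to a 2-substituted allyl sulfone with loss of the sulfonyl radical, and the unsubstituted C6 can hide a traceless sulfone.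

## Logic of the disconnections

**36 ⇒ 34 ⇒ 33 (no skeletal bond cut).** The C15 acid is traced back to a primary allylic alcohol and the two free hydroxyls to silyl ethers. C16 then carries its acetate from the start and C15 stays at the alcohol level until the last step, so a γ-hydroxy acid or ester that could close to the butenolide never exists. The demand is a final oxidation that takes the primary allylic alcohol and spares the secondary C2 alcohol, the acetate, the (Z)-alkene and the C8 methylene.

**33 ⇒ 26 + 31 (C12–C13).** Cutting the sp3–sp2 bond separates the whole side-chain head, with alkene geometry and differentiated oxygens already fixed, from the decalin. The forward step must couple a primary alkylzinc with an alkenyl iodide with retention of geometry and tolerate an allylic acetate.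

**31 ⇒ 30 ⇒ 29 ⇒ 28 ⇒ 27 (C–I, O–acyl, O–silyl, C–Sn, C–H).** The four-carbon unit comes from a symmetrical alkyne, so syn-hydrometalation has no regiochemical question and fixes the cis relation of the two CH2O groups. The demand is that the two hydroxyls of 28 be told apart by the bulk of the neighbouring tin.

**26 ⇒ 25 ⇒ 24 ⇒ 23 (functional group changes only).** One dissolving-metal step removes the C6 sulfone and the benzyl group and sets the equatorial C2 alcohol. The primary alcohol then becomes the iodide and the secondary one a silyl ether. The demand is chemoselective activation of the primary over the secondary hydroxyl.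

**23 ⇒ 22 (C5–C10 and C6–C7; key step).** Both rings and three stereocentres are traced back to an open chain that holds only C9 as a fixed stereocentre. Every other element is a spectator (ether), a radical acceptor (vinyl sulfone), a radical leaving group (allyl sulfone) or the radical source (cyclopropanol). The demand is that the tertiary radical close onto hindered C5 faster than it is quenched, and that C9 direct the face of C10.

**22 ⇒ 21 ⇒ 20 ⇒ 19 (C1–C2 and C1–C10, then C20–H and O–Si).** The cyclopropane methylene C1 is removed to a silyl enol ether, and the enol ether to an α-methylene ketone. Hydride addition to C20 can only give the C2=C10 enol derivative, so the regiochemistry is fixed by construction and no base meets the acidic allyl sulfone. The demand is a carbenoid that picks the electron-rich enol ether over the two sulfone-deactivated alkenes.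

**19 ⇒ 18 ⇒ 17 ⇒ 16 ⇒ 15 ⇒ 14 + 5 (C2–C10).** The ketone is assembled by an aldol union of the imide enolate carbon C10 with the aldehyde carbon C2. The imide carbonyl becomes C20 after reduction, sulfonylation and elimination. The gain is full convergence of the two sulfone-bearing halves. The demand is enolisation of the imide without deprotonation of the allyl sulfone (soft enolisation).

**14 ⇒ 13 ⇒ 12 ⇒ 10 + 11 (C17–S, C17–Cl, C8–C9).** The allyl sulfone comes from an isopropenyl group by ene-type chlorination and sulfinate displacement, and the isopropenyl group from auxiliary-controlled conjugate addition, which sets C9. The sulfone is installed before any enol ether exists, because hypochlorite would destroy one. The demand is high facial selectivity in the conjugate addition.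

**10 ⇒ 8 + 9 ⇒ 6 + 7 (C9=C10 alkene, N–acyl).** Cross-metathesis and N-acylation lead back to commercial materials.

**5 ⇒ 4 ⇒ 1 + 2 (C6–S).** The vinyl sulfone comes from the terminal alkene of 1 by iodosulfonylation and elimination. The ester carbon of 1 is C2.

## Other disconnections considered

**Alternative 1:** The cut is C9–C10 with O–C6 broken: the silyl ketene acetal of lactone A1 (LiN(i-Pr)2, Me3SiCl, then heat) would rearrange to acid A2 (Ireland–Claisen ring contraction). Because the C7–C8 tether spans positions 1 and 4 of the pericyclic array, a boat is enforced.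
- In its favour: the rearrangement type is known and stereospecific. It transfers the C6 configuration to quaternary C10 and makes the hindered C9–C10 bond intramolecularly. On certainty of the key step and on control of C10 (chirality transfer instead of acyclic induction) it is the better of the two plans.
- Against it here: the boat places the C9 carboxyl trans to the C10 methyl, as A2 shows, so C9 must later be epimerised. C5 is left as an alkene and needs a trans-selective hydrogenation before the C8 methylene exists. The C8 oxygen must be oxidised and methylenated beside the epimerisable C9. The C11 carboxyl needs a one-carbon homologation, and C2 still needs ketal removal and a dissolving-metal reduction (equal to the chosen plan on that last point).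
- Comparison: in structure it builds one ring and two stereocentres against two rings and three. In mechanism it is closed-shell and more predictable. In step economy it is clearly worse, since most of the ring-B functionality has to be reworked after the key step.

**Alternative 2:** The cuts are C1–C2 and C9–C10: MeAlCl2 would activate the aldehyde of A3, the isopropenyl CH2 would close ring A, and the C10 cation would be trapped at C9 by the allylsilane to close ring B, giving A4.
- In its favour: two rings, two bonds and three new stereocentres (C2, C10, C9) would come from the single C5 centre through a chair–chair array. A4 already has the free equatorial C2 hydroxyl, the C8 methylene and the C12 oxygen. After the key step this is better than the chosen plan, which must still remove a sulfone, reduce a ketone and cleave an ether. Stereochemical relay through a preorganised bicyclic transition state is also at least the equal of the radical relay.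
- Against it here: the C10 cation can lose a proton from C1 or C20 (carbonyl-ene outcome) instead of being trapped. The aldehyde can meet the allylsilane directly. The C2 configuration depends on the aluminium alkoxide sitting equatorial. A3 needs an enantiopure C5 bearing isopropenyl next to quaternary C4 and a geometrically pure trisubstituted allylsilane, which is no easier to secure than C9 in 22.
- Comparison: in structure it covers more (it sets C2 as well). In mechanism both are untested cascades with diverting pathways, so they are equal in uncertainty. In step economy it is the better plan after the key step and about equal before it.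

**Alternative 3:** The cut is C8–C9: (Ph3P)AuNTf2 (monovalent gold) would activate the alkyne of A5 and the enol ether carbon C9 would attack C8 (6-exo-dig) to give aldehyde A6.
- In its favour: the reaction class is known, mild and catalytic. The methylene is formed directly with no leaving group to remove. C2, C5 and C10 are already in place, so the key step has to set only C9. On certainty of the key step it is the better plan.
- Against it here: only one bond and one ring are formed. The hard part of the molecule, the C5–C10 bond and the quaternary centre, is moved into the synthesis of A5. A6 is an α-branched β,γ-unsaturated aldehyde, open to epimerisation at C9 and to migration of the C8 alkene into conjugation. C11 arrives as an aldehyde carbon, so C12–C16 must be added by olefination and a selective reduction beside the C8 methylene and the enoate, or by homologation.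
- Comparison: in structure it is weaker. In mechanism it is safer. In step economy it is worse overall because ring A with three stereocentres must be built first.

Key step: step 14

## Remarks before the steps

- Labdane numbering (C1–C20) is used for skeletal positions throughout, including open-chain intermediates.
- Assumption: the conjugate addition of step 5 follows the usual magnesium-chelated syn-s-cis model with attack opposite the benzyl group. The auxiliary enantiomer that furnishes the required (S)-C9 is the one used.
- The cyclopropanol 22 and the decalin 23 were checked against each other and against the target. C9 has the same spatial arrangement in all three, the decalin centres of 23 match the target, and 23 equals 22 minus benzenesulfinic acid. No structural correction is needed, and the key step is formally an isomerisation with loss of PhSO2H.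

## Steps

Step 1
Reactants: 1 methyl 3,3-dimethylpent-4-enoate; 2 sodium benzenesulfinate
Product: 4 methyl (E)-3,3-dimethyl-5-(phenylsulfonyl)pent-4-enoate, via β-iodo sulfone 3 (not isolated)
Conditions: PhSO2Na, I2, EtOAc/H2O, rt; then Et3N, MeCN, 0 °C → rt
Reagents that add atoms: none
Why: Iodosulfonylation (sulfonyl radical adds to the terminal carbon, iodine-atom transfer follows) and amine-induced dehydroiodination give the (E)-vinyl sulfone; the alkene cannot move out of conjugation because C4 is quaternary.

Step 2
Reactants: 4 methyl (E)-3,3-dimethyl-5-(phenylsulfonyl)pent-4-enoate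
Product: 5 (E)-3,3-dimethyl-5-(phenylsulfonyl)pent-4-enal
Conditions: i-Bu2AlH (1.1 equiv), CH2Cl2, −78 °C; aq. potassium sodium tartrate
Reagents that add atoms: none
Why: Partial reduction of the ester through the aluminium hemiacetal, which is stable at low temperature; the vinyl sulfone should not be reduced at −78 °C.

Step 3
Reactants: 6 4-benzyl-1,3-oxazolidin-2-one (the enantiomer that gives (S)-C9 in step 5); 7 acryloyl chloride
Product: 8 3-acryloyl-4-benzyl-1,3-oxazolidin-2-one
Conditions: n-BuLi, THF, −78 °C; then 7, −78 → 0 °C
Reagents that add atoms: none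
Why: N-acylation of the lithiated oxazolidinone, the standard way to attach the auxiliary.

Step 4
Reactants: 8 3-acryloyl-4-benzyl-1,3-oxazolidin-2-one; 9 4-(benzyloxy)but-1-ene
Product: 10 4-benzyl-3-[(E)-5-(benzyloxy)pent-2-enoyl]-1,3-oxazolidin-2-one
Conditions: second-generation Hoveyda–Grubbs catalyst RuCl2(H2IMes)(=CH-C6H4-2-O-i-Pr) (3 mol%), 9 (3 equiv), CH2Cl2, 40 °C
Reagents that add atoms: none
Why: Olefin cross-metathesis between an electron-poor acrylimide and an excess of a simple terminal alkene favours the cross product and the (E)-enoyl imide.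

Step 5
Reactants: 10 4-benzyl-3-[(E)-5-(benzyloxy)pent-2-enoyl]-1,3-oxazolidin-2-one; 11 isopropenylmagnesium bromide
Product: 12 4-benzyl-3-[(S)-3-(2-(benzyloxy)ethyl)-4-methylpent-4-enoyl]-1,3-oxazolidin-2-one
Conditions: 11 (2.5 equiv), CuBr·SMe2 (1.2 equiv), THF/Me2S, −78 → −20 °C; aq. NH4Cl
Reagents that add atoms: none
Why: Copper-mediated conjugate addition to the chelated syn-s-cis N-enoyl oxazolidinone; the isopropenyl group should add to the β-face opposite the benzyl group, and the auxiliary is of the handedness that sets (S)-C9.

Step 6
Reactants: 12 4-benzyl-3-[(S)-3-(2-(benzyloxy)ethyl)-4-methylpent-4-enoyl]-1,3-oxazolidin-2-one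
Product: 13 4-benzyl-3-[(S)-3-(2-(benzyloxy)ethyl)-4-(chloromethyl)pent-4-enoyl]-1,3-oxazolidin-2-one
Conditions: Ca(OCl)2, solid CO2, CH2Cl2/H2O, 0 °C
Reagents that add atoms: calcium hypochlorite [Ca+2].[O-]Cl.[O-]Cl
Why: Ene-type allylic chlorination by HOCl: chlorine adds to the CH2 terminus and a methyl proton is lost, so the isopropenyl group becomes a 2-(chloromethyl)vinyl group and C9 is untouched.

Step 7
Reactants: 13 4-benzyl-3-[(S)-3-(2-(benzyloxy)ethyl)-4-(chloromethyl)pent-4-enoyl]-1,3-oxazolidin-2-one; 2 sodium benzenesulfinate
Product: 14 4-benzyl-3-[(S)-3-(2-(benzyloxy)ethyl)-4-(phenylsulfonylmethyl)pent-4-enoyl]-1,3-oxazolidin-2-one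
Conditions: PhSO2Na (1.5 equiv), Bu4NI (cat.), DMF, rt
Reagents that add atoms: none
Why: S-alkylation of the sulfinate by the allylic chloride (SN2); an SN2' course would give the same compound because the two allylic termini are equivalent.

Step 8
Reactants: 14 4-benzyl-3-[(S)-3-(2-(benzyloxy)ethyl)-4-(phenylsulfonylmethyl)pent-4-enoyl]-1,3-oxazolidin-2-one; 5 (E)-3,3-dimethyl-5-(phenylsulfonyl)pent-4-enal
Product: 15 4-benzyl-3-{(E)-2-[(S)-5-(benzyloxy)-2-(phenylsulfonylmethyl)pent-1-en-3-yl]-3-hydroxy-5,5-dimethyl-7-(phenylsulfonyl)hept-6-enoyl}-1,3-oxazolidin-2-one (syn aldol expected; the two new centres are left unspecified)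
Conditions: TiCl4, i-Pr2NEt, CH2Cl2, −78 → 0 °C; then 5, −78 °C
Reagents that add atoms: none
Why: Titanium enolate aldol addition of an N-acyl oxazolidinone; soft enolisation acts only on the chelated imide and not on the allyl sulfone CH2. The two new centres (C10, C2) are destroyed in step 11, so their configuration is immaterial.

Step 9
Reactants: 15 aldol adduct (name as under step 8)
Product: 16 (E)-2-[(S)-5-(benzyloxy)-2-(phenylsulfonylmethyl)pent-1-en-3-yl]-5,5-dimethyl-7-(phenylsulfonyl)hept-6-ene-1,3-diol
Conditions: NaBH4, THF/H2O, 0 °C → rt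
Reagents that add atoms: none
Why: Reductive cleavage of the N-acyl oxazolidinone to the primary alcohol with release of the auxiliary; the β-hindered vinyl sulfone should survive borohydride under these conditions.

Step 10
Reactants: 16 (E)-2-[(S)-5-(benzyloxy)-2-(phenylsulfonylmethyl)pent-1-en-3-yl]-5,5-dimethyl-7-(phenylsulfonyl)hept-6-ene-1,3-diol
Product: 17 (E)-2-[(S)-5-(benzyloxy)-2-(phenylsulfonylmethyl)pent-1-en-3-yl]-3-hydroxy-5,5-dimethyl-7-(phenylsulfonyl)hept-6-en-1-yl methanesulfonate
Conditions: MsCl (1.05 equiv), 2,4,6-collidine, CH2Cl2, −20 → 0 °C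
Reagents that add atoms: methanesulfonyl chloride CS(=O)(=O)Cl
Why: Chemoselective sulfonylation of the primary hydroxyl beside a hindered secondary one.

Step 11
Reactants: 17 (E)-2-[(S)-5-(benzyloxy)-2-(phenylsulfonylmethyl)pent-1-en-3-yl]-3-hydroxy-5,5-dimethyl-7-(phenylsulfonyl)hept-6-en-1-yl methanesulfonate
Product: 19 (S,E)-3-[2-(benzyloxy)ethyl]-7,7-dimethyl-4-methylidene-9-(phenylsulfonyl)-2-(phenylsulfonylmethyl)nona-1,8-dien-5-one, via β-mesyloxy ketone 18 (not isolated)
Conditions: Dess–Martin periodinane, CH2Cl2, 0 °C → rt; then Et3N, 0 °C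
Reagents that add atoms: none
Why: Oxidation of the secondary alcohol gives a β-mesyloxy ketone that loses methanesulfonate by E1cB elimination; the resulting C10=C20 enone marks the C10 side of the ketone as the only site from which an enol derivative can arise.

Step 12
Reactants: 19 (S,E)-3-[2-(benzyloxy)ethyl]-7,7-dimethyl-4-methylidene-9-(phenylsulfonyl)-2-(phenylsulfonylmethyl)nona-1,8-dien-5-one
Product: 20 triethyl{[(S,8E)-3-(2-(benzyloxy)ethyl)-4,7,7-trimethyl-9-(phenylsulfonyl)-2-(phenylsulfonylmethyl)nona-1,4,8-trien-5-yl]oxy}silane (mixture of enol ether isomers)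
Conditions: Et3SiH (1.3 equiv), RhCl(PPh3)3 (2 mol%), toluene, 45 °C
Reagents that add atoms: triethylsilane CC[SiH](CC)CC
Why: Rhodium-catalysed 1,4-hydrosilylation of an enone puts hydride on C20 and silicon on oxygen, so the tetrasubstituted C2=C10 silyl enol ether forms regiospecifically and without a base that could deprotonate the allyl sulfone. The enol ether geometry is immaterial.

Step 13
Reactants: 20 triethylsilyl enol ether (name as under step 12)
Product: 22 2-[(S)-5-(benzyloxy)-2-(phenylsulfonylmethyl)pent-1-en-3-yl]-1-[(E)-2,2-dimethyl-4-(phenylsulfonyl)but-3-en-1-yl]-2-methylcyclopropan-1-ol (mixture at the two substituted ring carbons), via triethylsilyl cyclopropyl ether 21 (not isolated)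
Conditions: Et2Zn, CH2I2, CH2Cl2, 0 °C → rt; aq. NH4Cl; crude, then Bu4NF, AcOH, THF, 0 °C
Reagents that add atoms: diiodomethane ICI
Why: Simmons–Smith cyclopropanation (Furukawa conditions): the electrophilic zinc carbenoid should take the electron-rich silyl enol ether well ahead of the two sulfone-deactivated alkenes, and buffered fluoride then frees the tertiary cyclopropanol. Both new ring centres are erased in step 14.

Step 14
Reactants: 22 cyclopropanol (name as under step 13)
Product: 23 (5R,6R,9R,10S)-12-(benzyloxy)-6-(phenylsulfonyl)-13,14,15,16-tetranorlabd-8(17)-en-2-one (trans-fused; C20 cis to C11; sulfonyl equatorial; decalin geometry as in the target)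
Conditions: Mn(acac)3 (0.25 equiv), degassed t-BuOH/MeCN (1:1), 0.005 M, 40 °C, argon
Reagents that add atoms: none
Why: Proposed new method: ligand exchange gives a trivalent manganese cyclopropanolate whose one-electron oxidation and strain-driven β-scission cleave C2–C10 toward the more substituted carbon, leaving the C2 ketone and the tertiary C10 radical; the closest known reaction types are manganese-mediated oxidative ring-opening/cyclisation of cyclopropanols and radical cyclisations terminated by β-elimination of a sulfonyl radical from an allyl sulfone, combined here in one cascade. Ring A closes 6-exo-trig: the nucleophilic tertiary radical adds to C5, the β-carbon of the electron-poor vinyl sulfone (polarity-matched and helped by the gem-dimethyl group), through a chair with the C10 methyl axial and both the C9 branch and the vinyl sulfone carbon equatorial, which sets H5 trans to the C10 methyl. C10 is set relative to C9 by 1,2-induction in this first closure (C5 is expected to add anti to the bulky 2-(sulfonylmethyl)vinyl arm of C9), and this is the least secure element. Ring B closes 6-endo-trig: the α-sulfonyl C6 radical adds to the CH2 terminus C7 of the allyl sulfone through a chair with C11 equatorial, and the tertiary C8 radical expels PhSO2•, which makes the addition irreversible and leaves the C8 methylene. C6 is formed with the sulfonyl group expected equatorial but is erased in step 15. The selectivities needed are cleavage of C2–C10 and not C1–C2 (secured by tertiary versus primary radical stability), 6-endo over 5-exo attack at the allyl sulfone (secured by the substituent on C8 and by the fact that only the 6-endo adduct can fragment), and closure faster than quenching of the C10 radical (served by high dilution and solvents without weak C–H bonds). The sulfonyl radical is reduced by divalent manganese to sulfinate, which returns trivalent manganese, so the change is an isomerisation with loss of benzenesulfinic acid and should need only a substoichiometric charge of Mn(acac)3.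

Step 15
Reactants: 23 key-step decalin (name as under step 14)
Product: 24 (2R,5R,9R,10R)-13,14,15,16-tetranorlabd-8(17)-ene-2,12-diol
Conditions: Li, NH3(l), THF, t-BuOH, −78 → −33 °C; NH4Cl
Reagents that add atoms: none
Why: Dissolving-metal reduction should do three things at once: reductive desulfonylation at C6, cleavage of the benzyl ether, and reduction of the C2 ketone to the thermodynamically preferred equatorial alcohol (an axial hydroxyl would be 1,3-diaxial to the C4 and C10 methyls). The isolated 1,1-disubstituted alkene is not reduced.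

Step 16
Reactants: 24 (2R,5R,9R,10R)-13,14,15,16-tetranorlabd-8(17)-ene-2,12-diol
Product: 25 (2R,5R,9R,10R)-12-iodo-13,14,15,16-tetranorlabd-8(17)-en-2-ol
Conditions: I2, PPh3, imidazole (1.1 equiv each), CH2Cl2, 0 °C
Reagents that add atoms: iodine II
Why: Appel-type iodination is much faster at the primary C12 hydroxyl than at the secondary C2 hydroxyl.

Step 17
Reactants: 25 (2R,5R,9R,10R)-12-iodo-13,14,15,16-tetranorlabd-8(17)-en-2-ol
Product: 26 triethyl{[(2R,5R,9R,10R)-12-iodo-13,14,15,16-tetranorlabd-8(17)-en-2-yl]oxy}silane
Conditions: Et3SiCl, imidazole, DMF, rt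
Reagents that add atoms: chlorotriethylsilane CC[Si](Cl)(CC)CC
Why: Routine silylation of a secondary alcohol; it keeps the hydroxyl proton away from the organozinc of step 22.

Step 18
Reactants: 27 but-2-yne-1,4-diol
Product: 28 (E)-2-(tributylstannyl)but-2-ene-1,4-diol
Conditions: Bu3SnH, PdCl2(PPh3)2 (2 mol%), THF, rt
Reagents that add atoms: tributyltin hydride CCCC[SnH](CCCC)CCCC
Why: Palladium-catalysed syn-hydrostannation of a symmetrical alkyne has no regiochemical question and fixes the two CH2O groups cis, as C15 and C16 must be.

Step 19
Reactants: 28 (E)-2-(tributylstannyl)but-2-ene-1,4-diol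
Product: 29 (E)-4-[(tert-butyldimethylsilyl)oxy]-2-(tributylstannyl)but-2-en-1-ol
Conditions: t-BuMe2SiCl (1.0 equiv), imidazole, CH2Cl2, −20 °C
Reagents that add atoms: tert-butyldimethylsilyl chloride CC(C)(C)[Si](C)(C)Cl
Why: Monosilylation should favour the hydroxyl remote from the bulky tributylstannyl group (the future C15 oxygen) on steric grounds.

Step 20
Reactants: 29 (E)-4-[(tert-butyldimethylsilyl)oxy]-2-(tributylstannyl)but-2-en-1-ol
Product: 30 (E)-4-[(tert-butyldimethylsilyl)oxy]-2-(tributylstannyl)but-2-en-1-yl acetate
Conditions: Ac2O, pyridine, DMAP (cat.), CH2Cl2, 0 °C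
Reagents that add atoms: acetic anhydride CC(=O)OC(C)=O
Why: Routine acetylation of the remaining primary alcohol; it installs the C16 acetate of the target at the outset.

Step 21
Reactants: 30 (E)-4-[(tert-butyldimethylsilyl)oxy]-2-(tributylstannyl)but-2-en-1-yl acetate
Product: 31 (E)-4-[(tert-butyldimethylsilyl)oxy]-2-iodobut-2-en-1-yl acetate
Conditions: I2, CH2Cl2, 0 °C
Reagents that add atoms: iodine II
Why: Iododestannylation of an alkenylstannane proceeds with retention of alkene geometry.

Step 22
Reactants: 26 triethylsilyl-protected iodide (name as under step 17); 31 (E)-4-[(tert-butyldimethylsilyl)oxy]-2-iodobut-2-en-1-yl acetate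
Product: 33 (2R,5R,9R,10R,13Z)-15-[(tert-butyldimethylsilyl)oxy]-2-[(triethylsilyl)oxy]labda-8(17),13-dien-16-yl acetate, via alkylzinc iodide 32 (not isolated)
Conditions: Zn dust (activated with BrCH2CH2Br and Me3SiCl), DMA, 40 °C; supernatant added to 31, PdCl2(dppf) (5 mol%), THF, rt
Reagents that add atoms: none
Why: Negishi sp3–sp2 coupling: zerovalent palladium inserts into the alkenyl C–I bond and the alkyl group is transferred with retention of alkene geometry, so C12 ends trans to C15 and the acetoxymethyl group cis to it; the organozinc tolerates the acetate. Transfer of the supernatant keeps metallic zinc away from the β-acetoxy alkenyl iodide.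

Step 23
Reactants: 33 coupled bis-silyl ether (name as under step 22)
Product: 34 (2R,5R,9R,10R,13Z)-2,15-dihydroxylabda-8(17),13-dien-16-yl acetate
Conditions: HF·pyridine, pyridine, THF, 0 °C → rt
Reagents that add atoms: none
Why: Buffered HF cleaves both silyl ethers and should leave the allylic acetate and the acid-sensitive exocyclic alkene alone.

Step 24
Reactants: 34 (2R,5R,9R,10R,13Z)-2,15-dihydroxylabda-8(17),13-dien-16-yl acetate
Product: 36 (2R,5R,9R,10R,13Z)-16-acetoxy-2-hydroxylabda-8(17),13-dien-15-oic acid, via enal 35 (not isolated)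
Conditions: TEMPO (10 mol%), PhI(OAc)2 (1.1 equiv), CH2Cl2, rt; then NaClO2, NaH2PO4, 2-methylbut-2-ene, t-BuOH/H2O, 0 °C → rt
Reagents that add atoms: sodium chlorite [Na+].[O-]Cl=O
Why: The oxoammonium oxidation is selective for the primary allylic alcohol over the secondary C2 alcohol and does not isomerise (Z)-allylic systems. Pinnick oxidation then gives the acid, with the alkene scavenger protecting the C8 methylene. A free γ-hydroxy acid is never present, so butenolide formation is avoided.

## Compound list

1 | methyl 3,3-dimethylpent-4-enoate | C=CC(C)(C)CC(=O)OC | starting material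
2 | sodium benzenesulfinate | [Na+].[O-]S(=O)c1ccccc1 | starting material
3 | methyl 4-iodo-3,3-dimethyl-5-(phenylsulfonyl)pentanoate (racemic) | COC(=O)CC(C)(C)C(I)CS(=O)(=O)c1ccccc1 | intermediate
4 | methyl (E)-3,3-dimethyl-5-(phenylsulfonyl)pent-4-enoate | COC(=O)CC(C)(C)/C=C/S(=O)(=O)c1ccccc1 | intermediate
5 | (E)-3,3-dimethyl-5-(phenylsulfonyl)pent-4-enal | O=CCC(C)(C)/C=C/S(=O)(=O)c1ccccc1 | intermediate
6 | 4-benzyl-1,3-oxazolidin-2-one (one enantiomer; hand of the auxiliary not drawn here or in 8, 10 and 12–15) | O=C1NC(Cc2ccccc2)CO1 | starting material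
7 | acryloyl chloride | C=CC(=O)Cl | starting material
8 | 3-acryloyl-4-benzyl-1,3-oxazolidin-2-one | C=CC(=O)N1C(Cc2ccccc2)COC1=O | intermediate
9 | 4-(benzyloxy)but-1-ene | C=CCCOCc1ccccc1 | starting material
10 | 4-benzyl-3-[(E)-5-(benzyloxy)pent-2-enoyl]-1,3-oxazolidin-2-one | O=C(/C=C/CCOCc1ccccc1)N1C(Cc2ccccc2)COC1=O | intermediate
11 | isopropenylmagnesium bromide | CC(=C)[Mg]Br | starting material
12 | 4-benzyl-3-[(S)-3-(2-(benzyloxy)ethyl)-4-methylpent-4-enoyl]-1,3-oxazolidin-2-one | C=C(C)[C@@H](CCOCc1ccccc1)CC(=O)N1C(Cc2ccccc2)COC1=O | intermediate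
13 | 4-benzyl-3-[(S)-3-(2-(benzyloxy)ethyl)-4-(chloromethyl)pent-4-enoyl]-1,3-oxazolidin-2-one | C=C(CCl)[C@@H](CCOCc1ccccc1)CC(=O)N1C(Cc2ccccc2)COC1=O | intermediate
14 | 4-benzyl-3-[(S)-3-(2-(benzyloxy)ethyl)-4-(phenylsulfonylmethyl)pent-4-enoyl]-1,3-oxazolidin-2-one | C=C(CS(=O)(=O)c1ccccc1)[C@@H](CCOCc1ccccc1)CC(=O)N1C(Cc2ccccc2)COC1=O | intermediate
15 | 4-benzyl-3-{(E)-2-[(S)-5-(benzyloxy)-2-(phenylsulfonylmethyl)pent-1-en-3-yl]-3-hydroxy-5,5-dimethyl-7-(phenylsulfonyl)hept-6-enoyl}-1,3-oxazolidin-2-one (C10 and C2 unspecified, erased later) | O=C(C(C(O)CC(C)(C)/C=C/S(=O)(=O)c1ccccc1)[C@H](CCOCc1ccccc1)C(=C)CS(=O)(=O)c1ccccc1)N1C(Cc2ccccc2)COC1=O | intermediate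
16 | (E)-2-[(S)-5-(benzyloxy)-2-(phenylsulfonylmethyl)pent-1-en-3-yl]-5,5-dimethyl-7-(phenylsulfonyl)hept-6-ene-1,3-diol | OCC(C(O)CC(C)(C)/C=C/S(=O)(=O)c1ccccc1)[C@H](CCOCc1ccccc1)C(=C)CS(=O)(=O)c1ccccc1 | intermediate
17 | (E)-2-[(S)-5-(benzyloxy)-2-(phenylsulfonylmethyl)pent-1-en-3-yl]-3-hydroxy-5,5-dimethyl-7-(phenylsulfonyl)hept-6-en-1-yl methanesulfonate | CS(=O)(=O)OCC(C(O)CC(C)(C)/C=C/S(=O)(=O)c1ccccc1)[C@H](CCOCc1ccccc1)C(=C)CS(=O)(=O)c1ccccc1 | intermediate
18 | (E)-2-[(S)-5-(benzyloxy)-2-(phenylsulfonylmethyl)pent-1-en-3-yl]-5,5-dimethyl-3-oxo-7-(phenylsulfonyl)hept-6-en-1-yl methanesulfonate | CS(=O)(=O)OCC(C(=O)CC(C)(C)/C=C/S(=O)(=O)c1ccccc1)[C@H](CCOCc1ccccc1)C(=C)CS(=O)(=O)c1ccccc1 | intermediate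
19 | (S,E)-3-[2-(benzyloxy)ethyl]-7,7-dimethyl-4-methylidene-9-(phenylsulfonyl)-2-(phenylsulfonylmethyl)nona-1,8-dien-5-one | C=C(C(=O)CC(C)(C)/C=C/S(=O)(=O)c1ccccc1)[C@H](CCOCc1ccccc1)C(=C)CS(=O)(=O)c1ccccc1 | intermediate
20 | triethyl{[(S,8E)-3-(2-(benzyloxy)ethyl)-4,7,7-trimethyl-9-(phenylsulfonyl)-2-(phenylsulfonylmethyl)nona-1,4,8-trien-5-yl]oxy}silane (enol ether geometry unspecified) | CC(=C(O[Si](CC)(CC)CC)CC(C)(C)/C=C/S(=O)(=O)c1ccccc1)[C@H](CCOCc1ccccc1)C(=C)CS(=O)(=O)c1ccccc1 | intermediate
21 | triethylsilyl ether of cyclopropanol 22 (ring carbons unspecified) | CC1(CC1(O[Si](CC)(CC)CC)CC(C)(C)/C=C/S(=O)(=O)c2ccccc2)[C@H](CCOCc2ccccc2)C(=C)CS(=O)(=O)c2ccccc2 | intermediate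
22 | 2-[(S)-5-(benzyloxy)-2-(phenylsulfonylmethyl)pent-1-en-3-yl]-1-[(E)-2,2-dimethyl-4-(phenylsulfonyl)but-3-en-1-yl]-2-methylcyclopropan-1-ol (ring carbons unspecified) | OC1(CC(C)(C)/C=C/S(=O)(=O)c2ccccc2)CC1(C)[C@H](CCOCc3ccccc3)C(=C)CS(=O)(=O)c4ccccc4 | intermediate
23 | (5R,6R,9R,10S)-12-(benzyloxy)-6-(phenylsulfonyl)-13,14,15,16-tetranorlabd-8(17)-en-2-one | C=C1C[C@@H](S(=O)(=O)c3ccccc3)[C@@H]2C(C)(C)CC(=O)C[C@@]2(C)[C@@H]1CCOCc1ccccc1 | intermediate
24 | (2R,5R,9R,10R)-13,14,15,16-tetranorlabd-8(17)-ene-2,12-diol | C=C1CC[C@@H]2C(C)(C)C[C@@H](O)C[C@@]2(C)[C@@H]1CCO | intermediate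
25 | (2R,5R,9R,10R)-12-iodo-13,14,15,16-tetranorlabd-8(17)-en-2-ol | C=C1CC[C@@H]2C(C)(C)C[C@@H](O)C[C@@]2(C)[C@@H]1CCI | intermediate
26 | triethyl{[(2R,5R,9R,10R)-12-iodo-13,14,15,16-tetranorlabd-8(17)-en-2-yl]oxy}silane | C=C1CC[C@@H]2C(C)(C)C[C@@H](O[Si](CC)(CC)CC)C[C@@]2(C)[C@@H]1CCI | intermediate
27 | but-2-yne-1,4-diol | OCC#CCO | starting material
28 | (E)-2-(tributylstannyl)but-2-ene-1,4-diol | OC/C=C(\CO)[Sn](CCCC)(CCCC)CCCC | intermediate
29 | (E)-4-[(tert-butyldimethylsilyl)oxy]-2-(tributylstannyl)but-2-en-1-ol | OC/C([Sn](CCCC)(CCCC)CCCC)=C\CO[Si](C)(C)C(C)(C)C | intermediate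
30 | (E)-4-[(tert-butyldimethylsilyl)oxy]-2-(tributylstannyl)but-2-en-1-yl acetate | CC(=O)OC/C([Sn](CCCC)(CCCC)CCCC)=C\CO[Si](C)(C)C(C)(C)C | intermediate
31 | (E)-4-[(tert-butyldimethylsilyl)oxy]-2-iodobut-2-en-1-yl acetate | CC(=O)OC/C(I)=C\CO[Si](C)(C)C(C)(C)C | intermediate
32 | {(2R,5R,9R,10R)-2-[(triethylsilyl)oxy]-13,14,15,16-tetranorlabd-8(17)-en-12-yl}zinc iodide | C=C1CC[C@@H]2C(C)(C)C[C@@H](O[Si](CC)(CC)CC)C[C@@]2(C)[C@@H]1CC[Zn]I | intermediate
33 | (2R,5R,9R,10R,13Z)-15-[(tert-butyldimethylsilyl)oxy]-2-[(triethylsilyl)oxy]labda-8(17),13-dien-16-yl acetate | C=C1CC[C@@H]2C(C)(C)C[C@@H](O[Si](CC)(CC)CC)C[C@@]2(C)[C@@H]1CC/C(COC(C)=O)=C/CO[Si](C)(C)C(C)(C)C | intermediate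
34 | (2R,5R,9R,10R,13Z)-2,15-dihydroxylabda-8(17),13-dien-16-yl acetate | C=C1CC[C@@H]2C(C)(C)C[C@@H](O)C[C@@]2(C)[C@@H]1CC/C(COC(C)=O)=C/CO | intermediate
35 | (2R,5R,9R,10R,13Z)-2-hydroxy-15-oxolabda-8(17),13-dien-16-yl acetate | C=C1CC[C@@H]2C(C)(C)C[C@@H](O)C[C@@]2(C)[C@@H]1CC/C(COC(C)=O)=C/C=O | intermediate
36 | (2R,5R,9R,10R,13Z)-16-acetoxy-2-hydroxylabda-8(17),13-dien-15-oic acid | C=C1CC[C@@H]2C(C)(C)C[C@@H](O)C[C@@]2(C)[C@@H]1CC/C(=C/C(=O)O)COC(C)=O | target

## Step count and least certain steps

Total: 24 steps. Longest linear sequence: 18 steps (steps 3–17, then 22–24). Steps 1–2 and 18–21 are side branches.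

**Step 14 (key step, proposed new method).** The most likely failure is that the first closure onto hindered C5 is too slow. The tertiary C10 radical would then be lost by hydrogen abstraction (including 1,6-transfer from the benzylic CH2), by oxidation and elimination to an enone, or by reversible 3-exo attack on the neighbouring alkene. The second concern is poor facial selectivity at C10 relative to C9, which would give a diastereomeric decalin. The third is 5-exo closure of the C6 radical at C8.

Fallback with known chemistry, from 22 back to 23: FeCl3 (trivalent iron) in DMF/Et2O at 0 °C opens the cyclopropanol by the same regioselective β-scission but traps the tertiary radical at once by chlorine transfer. This should give the tertiary β-chloro ketone (8R,E)-8-[2-(benzyloxy)ethyl]-7-chloro-3,3,7-trimethyl-1-(phenylsulfonyl)-9-(phenylsulfonylmethyl)deca-1,9-dien-5-one F1. Slow addition of Bu3SnH with AIBN to F1 in benzene at 80 °C then regenerates the C10 radical under reductive chain conditions, where its lifetime is set only by the low stannane concentration. The tandem closure with loss of the sulfonyl radical leads to 23. Oxidative ring-opening chlorination of cyclopropanols and tin-mediated radical cyclisations ending in β-sulfonyl fragmentation are both established reaction types.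

**Step 12.** The likely problem is rhodium hydride-mediated migration of the C10=C20 double bond into conjugation toward C9, which would destroy the only stereocentre. Partial reduction of the vinyl sulfone is a second risk.

Fallback, from 19 back to 20: conjugate reduction with LiBH(s-Bu)3 in THF at −78 °C, a stoichiometric hydride that adds to the unhindered methylene terminus. It generates lithium (S,8E)-3-[2-(benzyloxy)ethyl]-4,7,7-trimethyl-9-(phenylsulfonyl)-2-(phenylsulfonylmethyl)nona-1,4,8-trien-5-olate F2. F2 is silylated at once with Et3SiCl/Et3N at −78 °C, before proton exchange with the allyl sulfone can occur, to give 20.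

**Step 19.** The likely problem is incomplete regioselection in the monosilylation, giving both mono-ethers and the bis-ether.

Fallback, from 28 back to 30: both hydroxyls are acetylated (Ac2O, pyridine) to (E)-2-(tributylstannyl)but-2-ene-1,4-diyl diacetate F3. The less hindered acetate, remote from tin, is removed by lipase-catalysed hydrolysis (Candida antarctica lipase B, pH 7 buffer/acetone) to give (E)-4-hydroxy-2-(tributylstannyl)but-2-en-1-yl acetate F4. Silylation of F4 (t-BuMe2SiCl, imidazole) gives 30. Differentiation is thus moved from a silylation to an enzymatic deacylation, and the route is one step longer.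

**Step 22.** The likely problem is loss of the allylic acetate, either by β-elimination from the alkenyl metal intermediate (allene formation) or by ionisation with zerovalent palladium.

Fallback, from 29 (with 32) back to 33: 29 is iododestannylated (I2, CH2Cl2) to (E)-4-[(tert-butyldimethylsilyl)oxy]-2-iodobut-2-en-1-ol F5. F5 is converted into its zinc alkoxide with Et2Zn and coupled with 32 under the same palladium catalysis to give (2R,5R,9R,10R,13Z)-15-[(tert-butyldimethylsilyl)oxy]-2-[(triethylsilyl)oxy]labda-8(17),13-dien-16-ol F6. Acetylation of F6 (Ac2O, pyridine, DMAP) gives 33. The acetate is then introduced only after the metal-mediated step.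

## Further compounds

F1 | step 14 | (8R,E)-8-[2-(benzyloxy)ethyl]-7-chloro-3,3,7-trimethyl-1-(phenylsulfonyl)-9-(phenylsulfonylmethyl)deca-1,9-dien-5-one (C7 unspecified) | O=C(CC(C)(C)/C=C/S(=O)(=O)c1ccccc1)CC(C)(Cl)[C@H](CCOCc1ccccc1)C(=C)CS(=O)(=O)c1ccccc1
F2 | step 12 | lithium (S,8E)-3-[2-(benzyloxy)ethyl]-4,7,7-trimethyl-9-(phenylsulfonyl)-2-(phenylsulfonylmethyl)nona-1,4,8-trien-5-olate | [Li+].CC(=C([O-])CC(C)(C)/C=C/S(=O)(=O)c1ccccc1)[C@H](CCOCc1ccccc1)C(=C)CS(=O)(=O)c1ccccc1
F3 | step 19 | (E)-2-(tributylstannyl)but-2-ene-1,4-diyl diacetate | CC(=O)OC/C([Sn](CCCC)(CCCC)CCCC)=C\COC(C)=O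
F4 | step 19 | (E)-4-hydroxy-2-(tributylstannyl)but-2-en-1-yl acetate | CC(=O)OC/C([Sn](CCCC)(CCCC)CCCC)=C\CO
F5 | step 22 | (E)-4-[(tert-butyldimethylsilyl)oxy]-2-iodobut-2-en-1-ol | OC/C(I)=C\CO[Si](C)(C)C(C)(C)C
F6 | step 22 | (2R,5R,9R,10R,13Z)-15-[(tert-butyldimethylsilyl)oxy]-2-[(triethylsilyl)oxy]labda-8(17),13-dien-16-ol | C=C1CC[C@@H]2C(C)(C)C[C@@H](O[Si](CC)(CC)CC)C[C@@]2(C)[C@@H]1CC/C(CO)=C/CO[Si](C)(C)C(C)(C)C
A1 | alternative 1 | (4R,6R)-4-[(tert-butyldimethylsilyl)oxy]-6-(7,9,9-trimethyl-1,4-dioxaspiro[4.5]dec-7-en-8-yl)tetrahydro-2H-pyran-2-one | O=C1C[C@H](O[Si](C)(C)C(C)(C)C)C[C@@H](O1)C2=C(C)CC3(OCCO3)CC2(C)C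
A2 | alternative 1 | octalin carboxylic acid with C10 set, C11 carboxyl on C9 (trans to the C10 methyl), C8 silyloxy, C5=C6 and C2 dioxolane | CC(C)(C)[Si](C)(C)O[C@@H]1CC=C2C(C)(C)CC3(OCCO3)C[C@@]2(C)[C@H]1C(=O)O
A3 | alternative 2 | (Z)-9-formyl-8,8-dimethyl-7-(prop-1-en-2-yl)-4-(trimethylsilylmethyl)non-3-en-1-yl pivalate with the C5 centre of the target | O=CCC(C)(C)[C@H](C(C)=C)CC/C(C[Si](C)(C)C)=C/CCOC(=O)C(C)(C)C
A4 | alternative 2 | decalin with free equatorial C2 hydroxyl, C8 methylene and C12 pivalate | C=C1CC[C@@H]2C(C)(C)C[C@@H](O)C[C@@]2(C)[C@@H]1CCOC(=O)C(C)(C)C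
A5 | alternative 3 | ring-A cyclohexane with C2 tert-butyldimethylsilyloxy, C5 but-3-ynyl and C10 methyl and (E)-2-(triisopropylsilyloxy)vinyl groups | C#CCC[C@@H]1C(C)(C)C[C@@H](O[Si](C)(C)C(C)(C)C)C[C@@]1(C)/C=C/O[Si](C(C)C)(C(C)C)C(C)C
A6 | alternative 3 | decalin with C8 methylene, C9 formyl (C11) and C2 silyloxy group | C=C1CC[C@@H]2C(C)(C)C[C@@H](O[Si](C)(C)C(C)(C)C)C[C@@]2(C)[C@@H]1C=O
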